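**Strategy.** Numbering the cyclohexene ring from the aryloxy carbon (C-1) through the olefin (C-2=C-3, methyl on C-3) to the carbinol (C-4), the ring methylene (C-5) and the side-chain carbon (C-6), everything rests on closing the ring between C-4 and C-5. C-4 is an enone carbonyl in disguise, so it is brought in as carbon monoxide: one-pot hydroboration of a 1,1-disubstituted alkene and carbonylative B-alkyl Suzuki–Miyaura cyclisation onto a (Z)-vinyl iodide sets C-6, inserts C-4 and closes the ring. The precursor is an acyclic iodo-triene silyl ether made from (S)-citronellal, formaldehyde and propyne; vanillin and a styryl diketone complete the curcuminoid.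

Key step: step 5

Assumption: the (R,R) antipode of the ProPhenol ligand is written for Re-face alkynylation in step 2; should the sense prove opposite, the mirror-image ligand is used.

Step 1
Reactants: 1 (S)-citronellal
Product: 2 (3S)-3,7-dimethyl-2-methylideneoct-6-enal
Conditions: 37% aq. CH2O, pyrrolidine (10 mol%), EtCO2H (10 mol%), i-PrOH, 45 °C
Reagents that add atoms: formaldehyde C=O
Why: Amine-catalysed Mannich condensation followed by elimination (organocatalytic α-methylenation of an aldehyde) should turn the α-CH2 into the methylene that later becomes the ring CH2, without forming a stereocenter and without touching the C-3 methyl stereocenter, which is not activated in the cross-conjugated product.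

Step 2
Reactants: 2 (3S)-3,7-dimethyl-2-methylideneoct-6-enal; 3 propyne
Product: 4 (4S,6S)-6,10-dimethyl-5-methylideneundec-9-en-2-yn-4-ol
Conditions: propyne (3 equiv), Me2Zn, (R,R)-ProPhenol (10 mol%), Ph3P=O (20 mol%), toluene, 0 °C; aq. NH4Cl
Reagents that add atoms: none
Why: Zinc alkynylide 1,2-addition to the enal under ProPhenol catalysis (catalytic asymmetric alkynylation) should set the carbinol stereocenter as (4S) by catalyst-controlled Re-face delivery, the existing methyl-bearing center being too remote to override the ligand.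

Step 3
Reactants: 4 (4S,6S)-6,10-dimethyl-5-methylideneundec-9-en-2-yn-4-ol
Product: 6 (2Z,4R,6S)-2-iodo-6,10-dimethyl-5-methylideneundeca-2,9-dien-4-ol, via cyclic vinylalanate 5 (not isolated)
Conditions: NaAlH2(OCH2CH2OMe)2, THF, 0 °C to rt; then I2, −78 °C; aq. potassium sodium tartrate
Reagents that add atoms: iodine [I][I]
Why: Alkoxide-directed trans-hydroalumination of the propargylic alcohol gives the five-membered vinylalanate 5 with aluminium on the distal carbon, and iodinolysis with retention should give the (Z)-vinyl iodide with iodine cis to the carbinol carbon, the geometry that the ring closure needs, with no new stereocenter (the descriptor at C-4 changes only through the priority rules).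

Step 4
Reactants: 6 (2Z,4R,6S)-2-iodo-6,10-dimethyl-5-methylideneundeca-2,9-dien-4-ol
Product: 7 tert-butyl{[(2Z,4R,6S)-2-iodo-6,10-dimethyl-5-methylideneundeca-2,9-dien-4-yl]oxy}dimethylsilane
Conditions: TBSOTf, 2,6-lutidine, CH2Cl2, −78 °C
Reagents that add atoms: tert-butyldimethylsilyl trifluoromethanesulfonate CC(C)(C)[Si](C)(C)OS(=O)(=O)C(F)(F)F
Why: Silyl ether formation on the hindered bis-allylic alcohol should proceed with the reactive triflate and is needed because a free (Z)-γ-hydroxy vinyl iodide would lactonise to a butenolide under carbonylation, while the silyloxy group also serves as the control element for the hydroboration.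

Step 5
Reactants: 7 tert-butyl{[(2Z,4R,6S)-2-iodo-6,10-dimethyl-5-methylideneundeca-2,9-dien-4-yl]oxy}dimethylsilane
Product: 9 (4S,5R)-4-{[tert-butyl(dimethyl)silyl]oxy}-2-methyl-5-[(2S)-6-methylhept-5-en-2-yl]cyclohex-2-en-1-one, via B-alkyl-9-BBN adduct 8 (not isolated)
Conditions: 9-BBN (1.2 equiv), THF, 0 °C to rt; then aq. K3PO4, Pd(PPh3)4 (5 mol%), CO (1 atm), THF–dioxane, 50 °C
Reagents that add atoms: carbon monoxide [C-]#[O+]
Why: 9-BBN should add anti-Markovnikov to the 1,1-disubstituted alkene only (the trisubstituted and iodo-substituted alkenes are too hindered) to give primary alkylborane 8; zerovalent palladium then inserts into the vinyl C–I bond, CO inserts to give a (Z)-enoyl palladium species, base-assisted transfer of the alkyl group from boron gives a seven-membered acyl(alkyl)palladacycle, and reductive elimination forms the bond between the new carbonyl carbon and the ring CH2. The closest known reaction type is the carbonylative Suzuki–Miyaura coupling of B-alkyl-9-BBN reagents with 1-iodoalkenes to enones, used here in its intramolecular hydroboration–carbonylative cyclisation form. The one ring formed, the cyclohexenone, closes by acyl–alkyl reductive elimination in a formal [5+1] annulation with CO, which is possible because the (Z)-iodide from step 3 holds the acyl palladium cis to the chain. The new stereocenter (C-5 of 9) is set in the hydroboration under control of the neighbouring silyloxy-bearing carbon: with the allylic hydrogen inside, the silyloxy group outside and the alkenyl group anti to the incoming borane, the anti adduct is expected, which places the side chain cis to the silyloxy group in the ring, and the methyl-bearing allylic center, which tells apart only a methyl and a methylene group, should add little bias of its own. The step needs CO insertion to outrun direct alkyl–vinyl coupling (a cyclopentene would result), for which the CO atmosphere and the triphenylphosphine ligand are chosen, and it needs the acyl palladium not to be trapped by oxygen, which the silyl ether secures.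

Step 6
Reactants: 9 (4S,5R)-4-{[tert-butyl(dimethyl)silyl]oxy}-2-methyl-5-[(2S)-6-methylhept-5-en-2-yl]cyclohex-2-en-1-one
Product: 10 (4S,5R)-4-{[tert-butyl(dimethyl)silyl]oxy}-2-methyl-5-[(2S)-6-methyl-4-oxohept-5-en-2-yl]cyclohex-2-en-1-one
Conditions: CrO3, 3,5-dimethylpyrazole, CH2Cl2, −20 °C
Reagents that add atoms: chromium trioxide O=[Cr](=O)=O
Why: Allylic C–H oxidation by the CrO3–3,5-dimethylpyrazole complex should attack the allylic methylene of the electron-rich trisubstituted side-chain alkene and give the β,β-dimethyl enone, the ring alkene being conjugated and electron-poor and no free hydroxyl being present; no stereocenter is involved.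

Step 7
Reactants: 10 (4S,5R)-4-{[tert-butyl(dimethyl)silyl]oxy}-2-methyl-5-[(2S)-6-methyl-4-oxohept-5-en-2-yl]cyclohex-2-en-1-one
Product: 11 (4S,5R)-4-hydroxy-2-methyl-5-[(2S)-6-methyl-4-oxohept-5-en-2-yl]cyclohex-2-en-1-one
Conditions: HF·pyridine, THF, 0 °C to rt
Reagents that add atoms: none
Why: Fluoride-mediated silyl ether cleavage under mildly acidic conditions should free the γ-hydroxyl without the base that could epimerise or deconjugate the γ-oxygenated enone.

Step 8
Reactants: 11 (4S,5R)-4-hydroxy-2-methyl-5-[(2S)-6-methyl-4-oxohept-5-en-2-yl]cyclohex-2-en-1-one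
Product: 12 (1S,4S,5R)-2-methyl-5-[(2S)-6-methyl-4-oxohept-5-en-2-yl]cyclohex-2-ene-1,4-diol
Conditions: Me4NBH(OAc)3, AcOH–MeCN (1:1), −30 °C
Reagents that add atoms: none
Why: In this hydroxyl-directed triacetoxyborohydride reduction (Evans–Saksena reduction) the pseudoaxial C-4 hydroxyl of 11 should bind boron and deliver hydride across the ring to the face of the ring carbonyl that it occupies, so the new carbinol (1S) forms trans to the directing hydroxyl, while the side-chain enone, which has no nearby hydroxyl, is left alone by this weak hydride.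

Step 9
Reactants: 12 (1S,4S,5R)-2-methyl-5-[(2S)-6-methyl-4-oxohept-5-en-2-yl]cyclohex-2-ene-1,4-diol
Product: 13 (1S,4S,6R)-3-methyl-6-[(2S)-6-methyl-4-oxohept-5-en-2-yl]-4-[(triethylsilyl)oxy]cyclohex-2-en-1-ol
Conditions: Et3SiCl (1.05 equiv), imidazole, CH2Cl2, −40 °C
Reagents that add atoms: chlorotriethylsilane CC[Si](Cl)(CC)CC
Why: Silyl ether formation at low temperature should select the hydroxyl flanked by the ring CH2 (C-1 of 12) over the one next to the branched side chain that sits cis to it, which leaves free only the hydroxyl that is to be replaced.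

Step 10
Reactants: 13 (1S,4S,6R)-3-methyl-6-[(2S)-6-methyl-4-oxohept-5-en-2-yl]-4-[(triethylsilyl)oxy]cyclohex-2-en-1-ol; 14 vanillin
Product: 15 3-methoxy-4-{[(1R,4S,6R)-3-methyl-6-[(2S)-6-methyl-4-oxohept-5-en-2-yl]-4-[(triethylsilyl)oxy]cyclohex-2-en-1-yl]oxy}benzaldehyde
Conditions: PPh3, DIAD, toluene, 0 °C to rt
Reagents that add atoms: none
Why: Mitsunobu etherification with the acidic phenol should displace the activated allylic hydroxyl by SN2 with inversion, converting the (1S) carbinol of 13 into the (1R) aryl ether that is trans to the side chain and cis to the silyloxy group, SN2′ attack being disfavoured because it would build a tertiary ether at the methyl-bearing terminus.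

Step 11
Reactants: 16 acetylacetone; 17 4-hydroxybenzaldehyde
Product: 20 (1E,4Z)-5-hydroxy-1-(4-hydroxyphenyl)hexa-1,4-dien-3-one, via acetylacetone dibutoxyboron chelate 18 (not isolated), via monostyryl dibutoxyboron chelate 19 (not isolated)
Conditions: 16 (3 equiv), B2O3, B(OBu)3, n-BuNH2 (cat.), EtOAc, 70 °C; then 0.4 M aq. HCl, 50 °C
Reagents that add atoms: none
Why: In this boron-mediated aldol condensation the diketone is held as a boron chelate so that only a terminal methyl group condenses with the aldehyde, the excess of acetylacetone keeping the reaction at the mono-styryl stage and dehydration giving the (E)-alkene.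

Step 12
Reactants: 15 3-methoxy-4-{[(1R,4S,6R)-3-methyl-6-[(2S)-6-methyl-4-oxohept-5-en-2-yl]-4-[(triethylsilyl)oxy]cyclohex-2-en-1-yl]oxy}benzaldehyde; 20 (1E,4Z)-5-hydroxy-1-(4-hydroxyphenyl)hexa-1,4-dien-3-one
Product: 23 demethoxybisabolocurcumin ether, via monostyryl diisopropoxyboron chelate 21 (not isolated), via silyl-protected curcuminoid diisopropoxyboron chelate 22 (not isolated)
Conditions: B2O3, B(Oi-Pr)3, n-BuNH2 (cat.), EtOAc–DMF, 70 °C; then 0.1 M aq. HCl, THF, rt
Reagents that add atoms: none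
Why: The boron-mediated aldol condensation of step 11, run here with triisopropyl borate, should hold diketone 20 as chelate 21 so that only its remaining methyl group condenses with aldehyde 15 to form the second (E)-styryl arm, and the dilute acid that hydrolyses chelate 22 also removes the triethylsilyl ether, giving the target as its keto–enol tautomer with all four stereocenters untouched.

**Compound list**

1 | (S)-citronellal, (3S)-3,7-dimethyloct-6-enal | O=CC[C@@H](C)CCC=C(C)C | starting material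
2 | (3S)-3,7-dimethyl-2-methylideneoct-6-enal | O=CC(=C)[C@@H](C)CCC=C(C)C | intermediate
3 | propyne | CC#C | starting material
4 | (4S,6S)-6,10-dimethyl-5-methylideneundec-9-en-2-yn-4-ol | CC#C[C@@H](O)C(=C)[C@@H](C)CCC=C(C)C | intermediate
5 | cyclic vinylalanate, sodium (5R)-5-[(3S)-3,7-dimethylocta-1,6-dien-2-yl]-2,2-bis(2-methoxyethoxy)-3-methyl-2,5-dihydro-1,2-oxaaluminol-2-uide | CC1=C[C@@H](O[Al-]1(OCCOC)OCCOC)C(=C)[C@@H](C)CCC=C(C)C.[Na+] | intermediate
6 | (2Z,4R,6S)-2-iodo-6,10-dimethyl-5-methylideneundeca-2,9-dien-4-ol | C/C(I)=C/[C@@H](O)C(=C)[C@@H](C)CCC=C(C)C | intermediate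
7 | tert-butyl{[(2Z,4R,6S)-2-iodo-6,10-dimethyl-5-methylideneundeca-2,9-dien-4-yl]oxy}dimethylsilane | C/C(I)=C/[C@@H](O[Si](C)(C)C(C)(C)C)C(=C)[C@@H](C)CCC=C(C)C | intermediate
8 | 9-[(2R,3S)-2-[(1S,2Z)-1-{[tert-butyl(dimethyl)silyl]oxy}-3-iodobut-2-en-1-yl]-3,7-dimethyloct-6-en-1-yl]-9-borabicyclo[3.3.1]nonane | C/C(I)=C/[C@@H](O[Si](C)(C)C(C)(C)C)[C@H](CB1C2CCCC1CCC2)[C@@H](C)CCC=C(C)C | intermediate
9 | (4S,5R)-4-{[tert-butyl(dimethyl)silyl]oxy}-2-methyl-5-[(2S)-6-methylhept-5-en-2-yl]cyclohex-2-en-1-one | CC1=C[C@@H](O[Si](C)(C)C(C)(C)C)[C@@H]([C@@H](C)CCC=C(C)C)CC1=O | intermediate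
10 | (4S,5R)-4-{[tert-butyl(dimethyl)silyl]oxy}-2-methyl-5-[(2S)-6-methyl-4-oxohept-5-en-2-yl]cyclohex-2-en-1-one | CC1=C[C@@H](O[Si](C)(C)C(C)(C)C)[C@@H]([C@@H](C)CC(=O)C=C(C)C)CC1=O | intermediate
11 | (4S,5R)-4-hydroxy-2-methyl-5-[(2S)-6-methyl-4-oxohept-5-en-2-yl]cyclohex-2-en-1-one | CC1=C[C@@H](O)[C@@H]([C@@H](C)CC(=O)C=C(C)C)CC1=O | intermediate
12 | (1S,4S,5R)-2-methyl-5-[(2S)-6-methyl-4-oxohept-5-en-2-yl]cyclohex-2-ene-1,4-diol | CC1=C[C@@H](O)[C@@H]([C@@H](C)CC(=O)C=C(C)C)C[C@@H]1O | intermediate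
13 | (1S,4S,6R)-3-methyl-6-[(2S)-6-methyl-4-oxohept-5-en-2-yl]-4-[(triethylsilyl)oxy]cyclohex-2-en-1-ol | CC1=C[C@@H](O)[C@@H]([C@@H](C)CC(=O)C=C(C)C)C[C@@H]1O[Si](CC)(CC)CC | intermediate
14 | vanillin, 4-hydroxy-3-methoxybenzaldehyde | COc1cc(C=O)ccc1O | starting material
15 | 3-methoxy-4-{[(1R,4S,6R)-3-methyl-6-[(2S)-6-methyl-4-oxohept-5-en-2-yl]-4-[(triethylsilyl)oxy]cyclohex-2-en-1-yl]oxy}benzaldehyde | COc1cc(C=O)ccc1O[C@H]1C=C(C)[C@@H](O[Si](CC)(CC)CC)C[C@@H]1[C@@H](C)CC(=O)C=C(C)C | intermediate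
16 | acetylacetone, pentane-2,4-dione | CC(=O)CC(C)=O | starting material
17 | 4-hydroxybenzaldehyde | O=Cc1ccc(O)cc1 | starting material
18 | dibutoxyboron chelate of acetylacetone | CC1=CC(C)=[O+][B-](OCCCC)(OCCCC)O1 | intermediate
19 | dibutoxyboron chelate of 20 | CC1=CC(/C=C/c2ccc(O)cc2)=[O+][B-](OCCCC)(OCCCC)O1 | intermediate
20 | (1E,4Z)-5-hydroxy-1-(4-hydroxyphenyl)hexa-1,4-dien-3-one | C/C(O)=C/C(=O)/C=C/c1ccc(O)cc1 | intermediate
21 | diisopropoxyboron chelate of 20 | CC1=CC(/C=C/c2ccc(O)cc2)=[O+][B-](OC(C)C)(OC(C)C)O1 | intermediate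
22 | diisopropoxyboron chelate of the O-triethylsilyl ether of 23 | COc1cc(/C=C/C2=CC(/C=C/c3ccc(O)cc3)=[O+][B-](OC(C)C)(OC(C)C)O2)ccc1O[C@H]1C=C(C)[C@@H](O[Si](CC)(CC)CC)C[C@@H]1[C@@H](C)CC(=O)C=C(C)C | intermediate
23 | demethoxybisabolocurcumin ether, (1E,4Z,6E)-5-hydroxy-7-(4-{[(1R,4S,6R)-4-hydroxy-3-methyl-6-[(2S)-6-methyl-4-oxohept-5-en-2-yl]cyclohex-2-en-1-yl]oxy}-3-methoxyphenyl)-1-(4-hydroxyphenyl)hepta-1,4,6-trien-3-one | COc1cc(/C=C/C(O)=C/C(=O)/C=C/c2ccc(O)cc2)ccc1O[C@H]1C=C(C)[C@@H](O)C[C@@H]1[C@@H](C)CC(=O)C=C(C)C | target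

**Step count and risks**

Total step count: 12. Longest linear sequence: 11 steps (steps 1–10 and 12); step 11 is a one-step side branch.

Step 5 (key step). What may go wrong: alkyl–vinyl coupling before CO uptake, and β-hydride loss from the alkylpalladium intermediate. The fallback separates the introduction of the carbonyl carbon from the ring closure and forms the same ring bond by an anionic acyl substitution; it sets out from 7 and comes back at 9. Palladium-catalysed aminocarbonylation of 7 (PdCl2(PPh3)2, CO, MeNHOMe·HCl, Et3N, DMF, 60 °C) would give the Weinreb amide (2Z,4R,6S)-4-{[tert-butyl(dimethyl)silyl]oxy}-N-methoxy-N,2,6,10-tetramethyl-5-methylideneundeca-2,9-dienamide F1. Hydroboration–oxidation of F1 (9-BBN, THF; then NaBO3·4H2O), under the same acyclic stereocontrol as in step 5, would give (2Z,4R,5S,6S)-4-{[tert-butyl(dimethyl)silyl]oxy}-5-(hydroxymethyl)-N-methoxy-N,2,6,10-tetramethylundeca-2,9-dienamide F2. I2, PPh3 and imidazole would then turn F2 into (2Z,4R,5R,6S)-4-{[tert-butyl(dimethyl)silyl]oxy}-5-(iodomethyl)-N-methoxy-N,2,6,10-tetramethylundeca-2,9-dienamide F3. Iodine–lithium exchange on F3 with t-BuLi (2 equiv, Et2O–pentane, −78 °C) would let the primary alkyllithium add to the cis-disposed Weinreb amide in a six-membered ring closure, and aqueous work-up of the chelated adduct gives 9.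

Step 8. What may go wrong: undirected or conjugate hydride delivery competing with delivery across the ring, so that facial and 1,2-selectivity are lost. The fallback sets the carbinol by inversion instead of by direction and makes the site-selective silylation of step 9 unnecessary; it sets out from 9 and comes back at 23. Luche reduction of 9 (NaBH4, CeCl3·7H2O, MeOH, −78 °C) should add hydride axially, from the face opposite the silyloxy and side-chain groups, to give (1R,4S,5R)-4-{[tert-butyl(dimethyl)silyl]oxy}-2-methyl-5-[(2S)-6-methylhept-5-en-2-yl]cyclohex-2-en-1-ol F4. Mitsunobu inversion of F4 with 4-nitrobenzoic acid (PPh3, DIAD) would give (1S,4S,5R)-4-{[tert-butyl(dimethyl)silyl]oxy}-2-methyl-5-[(2S)-6-methylhept-5-en-2-yl]cyclohex-2-en-1-yl 4-nitrobenzoate F5, in which the two ring oxygens are told apart by construction. CrO3–3,5-dimethylpyrazole as in step 6 would convert F5 into (1S,4S,5R)-4-{[tert-butyl(dimethyl)silyl]oxy}-2-methyl-5-[(2S)-6-methyl-4-oxohept-5-en-2-yl]cyclohex-2-en-1-yl 4-nitrobenzoate F6. HF·pyridine would then turn F6 into (1S,4S,5R)-4-hydroxy-2-methyl-5-[(2S)-6-methyl-4-oxohept-5-en-2-yl]cyclohex-2-en-1-yl 4-nitrobenzoate F7. Mitsunobu etherification of F7 with 14 would give, with inversion, (1S,4R,5R)-4-(4-formyl-2-methoxyphenoxy)-2-methyl-5-[(2S)-6-methyl-4-oxohept-5-en-2-yl]cyclohex-2-en-1-yl 4-nitrobenzoate F8. Methanolysis of F8 with K2CO3 in MeOH would give 4-{[(1R,4S,6R)-4-hydroxy-3-methyl-6-[(2S)-6-methyl-4-oxohept-5-en-2-yl]cyclohex-2-en-1-yl]oxy}-3-methoxybenzaldehyde F9. The boron-mediated condensation of F9 with 20, as in step 12, passes through 21 and the diisopropoxyboron chelate of 23 F10, and acid hydrolysis of F10 gives 23.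

Step 6. What may go wrong: poor site selectivity of the C–H oxidation (attack at the allylic methyl groups or in the ring instead of the side-chain methylene) and overoxidation. The fallback replaces the direct C–H oxidation by addition, elimination and oxidative transposition; it sets out from 9 and comes back at 10. Markovnikov hydroxyselenation of the side-chain alkene of 9 with N-(phenylselanyl)phthalimide and water (camphorsulfonic acid cat., CH2Cl2) would give, without facial control, two epimeric hydroxy selenides. These are (4S,5R)-4-{[tert-butyl(dimethyl)silyl]oxy}-5-[(2S,5R)-6-hydroxy-6-methyl-5-(phenylselanyl)heptan-2-yl]-2-methylcyclohex-2-en-1-one F11 and (4S,5R)-4-{[tert-butyl(dimethyl)silyl]oxy}-5-[(2S,5S)-6-hydroxy-6-methyl-5-(phenylselanyl)heptan-2-yl]-2-methylcyclohex-2-en-1-one F12. Oxidation of F11 and F12 together with H2O2 (THF, 0 °C to rt) and syn-elimination of benzeneselenenic acid away from the carbinol carbon would converge on (4S,5R)-4-{[tert-butyl(dimethyl)silyl]oxy}-5-[(2S,4E)-6-hydroxy-6-methylhept-4-en-2-yl]-2-methylcyclohex-2-en-1-one F13. Oxidative 1,3-transposition of the tertiary allylic alcohol F13 with pyridinium chlorochromate, C5H5NH[CrO3Cl] (Babler–Dauben oxidation), gives 10.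

**Further compounds**

F1 | step 5 | (2Z,4R,6S)-4-{[tert-butyl(dimethyl)silyl]oxy}-N-methoxy-N,2,6,10-tetramethyl-5-methylideneundeca-2,9-dienamide | C/C(C(=O)N(C)OC)=C/[C@@H](O[Si](C)(C)C(C)(C)C)C(=C)[C@@H](C)CCC=C(C)C
F2 | step 5 | (2Z,4R,5S,6S)-4-{[tert-butyl(dimethyl)silyl]oxy}-5-(hydroxymethyl)-N-methoxy-N,2,6,10-tetramethylundeca-2,9-dienamide | C/C(C(=O)N(C)OC)=C/[C@@H](O[Si](C)(C)C(C)(C)C)[C@H](CO)[C@@H](C)CCC=C(C)C
F3 | step 5 | (2Z,4R,5R,6S)-4-{[tert-butyl(dimethyl)silyl]oxy}-5-(iodomethyl)-N-methoxy-N,2,6,10-tetramethylundeca-2,9-dienamide | C/C(C(=O)N(C)OC)=C/[C@@H](O[Si](C)(C)C(C)(C)C)[C@H](CI)[C@@H](C)CCC=C(C)C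
F4 | step 8 | (1R,4S,5R)-4-{[tert-butyl(dimethyl)silyl]oxy}-2-methyl-5-[(2S)-6-methylhept-5-en-2-yl]cyclohex-2-en-1-ol | CC1=C[C@@H](O[Si](C)(C)C(C)(C)C)[C@@H]([C@@H](C)CCC=C(C)C)C[C@H]1O
F5 | step 8 | (1S,4S,5R)-4-{[tert-butyl(dimethyl)silyl]oxy}-2-methyl-5-[(2S)-6-methylhept-5-en-2-yl]cyclohex-2-en-1-yl 4-nitrobenzoate | CC1=C[C@@H](O[Si](C)(C)C(C)(C)C)[C@@H]([C@@H](C)CCC=C(C)C)C[C@@H]1OC(=O)c2ccc([N+](=O)[O-])cc2
F6 | step 8 | (1S,4S,5R)-4-{[tert-butyl(dimethyl)silyl]oxy}-2-methyl-5-[(2S)-6-methyl-4-oxohept-5-en-2-yl]cyclohex-2-en-1-yl 4-nitrobenzoate | CC1=C[C@@H](O[Si](C)(C)C(C)(C)C)[C@@H]([C@@H](C)CC(=O)C=C(C)C)C[C@@H]1OC(=O)c2ccc([N+](=O)[O-])cc2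
F7 | step 8 | (1S,4S,5R)-4-hydroxy-2-methyl-5-[(2S)-6-methyl-4-oxohept-5-en-2-yl]cyclohex-2-en-1-yl 4-nitrobenzoate | CC1=C[C@@H](O)[C@@H]([C@@H](C)CC(=O)C=C(C)C)C[C@@H]1OC(=O)c2ccc([N+](=O)[O-])cc2
F8 | step 8 | (1S,4R,5R)-4-(4-formyl-2-methoxyphenoxy)-2-methyl-5-[(2S)-6-methyl-4-oxohept-5-en-2-yl]cyclohex-2-en-1-yl 4-nitrobenzoate | COc1cc(C=O)ccc1O[C@H]1C=C(C)[C@@H](OC(=O)c2ccc([N+](=O)[O-])cc2)C[C@@H]1[C@@H](C)CC(=O)C=C(C)C
F9 | step 8 | 4-{[(1R,4S,6R)-4-hydroxy-3-methyl-6-[(2S)-6-methyl-4-oxohept-5-en-2-yl]cyclohex-2-en-1-yl]oxy}-3-methoxybenzaldehyde | COc1cc(C=O)ccc1O[C@H]1C=C(C)[C@@H](O)C[C@@H]1[C@@H](C)CC(=O)C=C(C)C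
F10 | step 8 | diisopropoxyboron chelate of 23 | COc1cc(/C=C/C2=CC(/C=C/c3ccc(O)cc3)=[O+][B-](OC(C)C)(OC(C)C)O2)ccc1O[C@H]1C=C(C)[C@@H](O)C[C@@H]1[C@@H](C)CC(=O)C=C(C)C
F11 | step 6 | (4S,5R)-4-{[tert-butyl(dimethyl)silyl]oxy}-5-[(2S,5R)-6-hydroxy-6-methyl-5-(phenylselanyl)heptan-2-yl]-2-methylcyclohex-2-en-1-one | CC1=C[C@@H](O[Si](C)(C)C(C)(C)C)[C@@H]([C@@H](C)CC[C@@H]([Se]c2ccccc2)C(C)(C)O)CC1=O
F12 | step 6 | (4S,5R)-4-{[tert-butyl(dimethyl)silyl]oxy}-5-[(2S,5S)-6-hydroxy-6-methyl-5-(phenylselanyl)heptan-2-yl]-2-methylcyclohex-2-en-1-one | CC1=C[C@@H](O[Si](C)(C)C(C)(C)C)[C@@H]([C@@H](C)CC[C@H]([Se]c2ccccc2)C(C)(C)O)CC1=O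
F13 | step 6 | (4S,5R)-4-{[tert-butyl(dimethyl)silyl]oxy}-5-[(2S,4E)-6-hydroxy-6-methylhept-4-en-2-yl]-2-methylcyclohex-2-en-1-one | CC1=C[C@@H](O[Si](C)(C)C(C)(C)C)[C@@H]([C@@H](C)C/C=C/C(C)(C)O)CC1=O
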